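**Retrosynthetic overview**
- The biaryl bond is cut between the carbon ortho to the ether oxygen (ring C) and the carbon para to the phenol OH (ring D). Both carbons are innately nucleophilic. Ring D is therefore brought in as 2-allyl-1,4-benzoquinone, a 3-allyl-4-hydroxyphenyl cation (vinylogous enolonium) equivalent. It is attacked by the ortho-lithiated aryl ether and then re-aromatised reductively. The para-allyl group on ring C is added last.
- The tertiary alkyl aryl ether is made by SNAr of the axial C3 alkoxide on 2,4-dibromo-1-fluorobenzene. The side-chain alcohol comes from Markovnikov hydration of the isopropenyl group, done after etherification.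
- C3 is set by equatorial methyl delivery to the trans-decal-3-one. C5 is set by dissolving-metal reduction of the octalone.
- Ring order: ring B (with C7) comes from (+)-dihydrocarvone. Ring A is annulated onto it; an auxiliary-controlled Michael addition sets C10 and an aldol condensation closes the ring. Ring C arrives intact. Ring D becomes aromatic in the key step.

Assumption: the decalin is numbered eudesmane-style (C3 ether carbon, C5 ring-fusion CH, C7 side-chain carbon, C10 ring-fusion C-Me; beta = face of the C10 methyl), and the target is read as 3R,5S,7R,10S, i.e. a trans-decalin with axial 3-alpha aryloxy, equatorial 3-beta methyl and equatorial 7-beta 2-hydroxypropan-2-yl.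

**Step 1**
Reactants: 1 (+)-dihydrocarvone; 2 (R)-(+)-1-phenylethylamine; 3 methyl vinyl ketone
Product: 6 (2S,5R)-2-methyl-2-(3-oxobutyl)-5-(prop-1-en-2-yl)cyclohexan-1-one, via ketimine 4 (not isolated), via Michael-adduct ketimine 5 (not isolated)
Conditions: 2 (1.05 equiv), TsOH (cat.), PhMe, Dean–Stark reflux; 3 (1.3 equiv), THF, 40 °C, 72 h; 10% aq AcOH, rt
Reagents that add atoms: methyl vinyl ketone CC(=O)C=C; water O
Why: d'Angelo deracemising Michael addition, in which the more substituted secondary enamine tautomer of the chiral ketimine adds to the enone through a compact aza-ene-like chair on the face away from the phenyl group, so the (R)-auxiliary overrides the ring's own axial bias, places the 3-oxobutyl chain trans and the C10 methyl cis to the C7 isopropenyl group (10S), and erases the labile C2 centre of 1 on the way.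

**Step 2**
Reactants: 6 (2S,5R)-2-methyl-2-(3-oxobutyl)-5-(prop-1-en-2-yl)cyclohexan-1-one
Product: 7 (4aS,7R)-4a-methyl-7-(prop-1-en-2-yl)-4,4a,5,6,7,8-hexahydronaphthalen-2(3H)-one
Conditions: NaOMe (0.3 equiv), MeOH, 60 °C
Reagents that add atoms: none
Why: Intramolecular aldol condensation (second half of a Robinson annulation), in which only the methyl-ketone enolate reaches the ring carbonyl through a six-membered transition state, dehydration to the conjugated octalone drives the reaction, and C7 and C10 carry no acidic hydrogen and so stay intact.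

**Step 3**
Reactants: 7 (4aS,7R)-4a-methyl-7-(prop-1-en-2-yl)-4,4a,5,6,7,8-hexahydronaphthalen-2(3H)-one
Product: 8 (4aS,7R,8aS)-4a-methyl-7-(prop-1-en-2-yl)octahydronaphthalen-2(1H)-one (trans-decalone)
Conditions: Li (2.5 equiv), NH3(l)/THF, t-BuOH (1 equiv), −78 °C; NH4Cl
Reagents that add atoms: none
Why: Dissolving-metal enone reduction, in which the beta-carbanion of the reduced enone is protonated axially, opposite the C10 methyl, to keep overlap with the enolate, giving the trans ring fusion (H-5 alpha, 5S) while the isolated isopropenyl alkene is not reduced.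

**Step 4**
Reactants: 8 trans-decalone
Product: 9 (2R,4aS,7R,8aS)-2,4a-dimethyl-7-(prop-1-en-2-yl)decahydronaphthalen-2-ol (3-alpha axial OH and 3-beta equatorial Me)
Conditions: MeTi(OiPr)3 (1.5 equiv), hexane/Et2O, −15 °C to rt; H2O
Reagents that add atoms: methyltitanium triisopropoxide C[Ti](OC(C)C)(OC(C)C)OC(C)C
Why: Stereoselective carbonyl methylation with a bulky, non-basic organotitanium reagent, which attacks the unhindered 3-ketone from the equatorial beta side to avoid the axial H-1 and H-5, so the methyl ends equatorial and the hydroxyl axial (3R).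

**Step 5**
Reactants: 9 tertiary alcohol; 10 2,4-dibromo-1-fluorobenzene
Product: 12 2,4-dibromophenyl ether of 9 (3-alpha aryloxy), via potassium alkoxide 11 (not isolated)
Conditions: KN(SiMe3)2 (1.05 equiv), THF, 0 °C; 10 (1.5 equiv), DMPU, 65 °C
Reagents that add atoms: 2,4-dibromo-1-fluorobenzene Fc1ccc(Br)cc1Br
Why: Nucleophilic aromatic substitution by addition–elimination, in which fluoride is the best leaving group, the ortho and para bromines stabilise the Meisenheimer complex, and only the O–H bond of 9 is touched, so the C3 configuration is retained.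

**Step 6**
Reactants: 12 dibromophenyl ether
Product: 13 2-[(2R,4aS,7R,8aS)-7-(2,4-dibromophenoxy)-4a,7-dimethyldecahydronaphthalen-2-yl]propan-2-ol
Conditions: Co(acac)2 (15 mol %), PhSiH3 (2 equiv), O2 (1 atm), THF, rt
Reagents that add atoms: dioxygen O=O
Why: Mukaiyama hydration by metal-hydride hydrogen-atom transfer, in which the cobalt hydride delivers hydrogen to the CH2 terminus of the only alkene, the tertiary radical is trapped by O2 and the peroxide is reduced by the silane to the Markovnikov alcohol, no stereocentre is formed, and the aryl bromides and the ether are inert.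

**Step 7**
Reactants: 14 2-allylphenol
Product: 15 2-allyl-1,4-benzoquinone
Conditions: (KSO3)2NO (2.2 equiv), KH2PO4 buffer, H2O/acetone, rt
Reagents that add atoms: potassium nitrosodisulfonate [K+].[K+].[O]N(S(=O)(=O)[O-])S(=O)(=O)[O-]
Why: Teuber oxidation, in which one nitroxyl radical abstracts the phenolic hydrogen and a second couples at the free para position and collapses to the p-quinone, a one-electron pathway that leaves the allyl group untouched.

**Step 8 (key step)**
Reactants: 13 dibromophenyl ether alcohol; 15 2-allyl-1,4-benzoquinone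
Product: 18 3-allyl-5'-bromo-2'-(terpenyloxy)biphenyl-4-ol, via dilithiated aryl ether 16 (not isolated), via p-quinol 17 (not isolated)
Conditions: n-BuLi (2.1 equiv), THF, −78 °C; cannulate into 15 (1.5 equiv), THF, −78 °C; AcOH; Zn dust, AcOH/THF, rt
Reagents that add atoms: 2-allyl-1,4-benzoquinone C=CCC1=CC(=O)C=CC1=O
Why: 1,2-Addition of an aryllithium to a p-benzoquinone followed by reductive aromatisation of the p-quinol, in which the quinone is the oxidised, polarity-reversed form of 2-allylphenol (a 3-allyl-4-hydroxyphenyl cation, i.e. a vinylogous enolonium equivalent), so the para carbon of a phenol and the ortho carbon of an aryl ether, both innately nucleophilic, are joined; bromine–lithium exchange is selective for the bromide ortho to oxygen, the bulky aryllithium attacks the carbonyl remote from the allyl group, and the quinol stereocentre forms unselectively and is erased when zinc removes the hydroxyl.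

**Step 9**
Reactants: 18 bromobiaryl phenol; 19 allylboronic acid pinacol ester
Product: 20 target CNP0342687.1
Conditions: 19 (1.5 equiv), Pd(OAc)2 (3 mol %), SPhos (6 mol %), K3PO4 (3.5 equiv), THF/H2O, 50 °C
Reagents that add atoms: allylboronic acid pinacol ester C=CCB1OC(C)(C)C(C)(C)O1
Why: Suzuki–Miyaura allylation, in which zerovalent palladium inserts into the single remaining C–Br bond, the boronate transfers the unsubstituted allyl group (no regiochemical issue), and the mild temperature avoids allyl-to-propenyl migration while the free phenol, the tertiary alcohol and all four stereocentres are spectators.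

**Compound list**
1 | (+)-dihydrocarvone, (5R)-2-methyl-5-(prop-1-en-2-yl)cyclohexan-1-one, commercial mixture of C2 epimers | CC1CC[C@@H](C(C)=C)CC1=O | starting material
2 | (R)-(+)-1-phenylethylamine | C[C@@H](N)c1ccccc1 | starting material
3 | methyl vinyl ketone | CC(=O)C=C | starting material
4 | ketimine of 1 and 2 | C[C@@H](N=C1C[C@H](C(C)=C)CCC1C)c1ccccc1 | intermediate
5 | Michael-adduct ketimine (C10 set) | C[C@@H](N=C1C[C@H](C(C)=C)CC[C@@]1(C)CCC(C)=O)c1ccccc1 | intermediate
6 | (2S,5R)-2-methyl-2-(3-oxobutyl)-5-(prop-1-en-2-yl)cyclohexan-1-one | CC(=O)CC[C@]1(C)CC[C@@H](C(C)=C)CC1=O | intermediate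
7 | (4aS,7R)-4a-methyl-7-(prop-1-en-2-yl)-4,4a,5,6,7,8-hexahydronaphthalen-2(3H)-one | O=C1CC[C@]2(C)CC[C@@H](C(C)=C)CC2=C1 | intermediate
8 | (4aS,7R,8aS)-4a-methyl-7-(prop-1-en-2-yl)octahydronaphthalen-2(1H)-one, trans-fused | O=C1CC[C@]2(C)CC[C@@H](C(C)=C)C[C@H]2C1 | intermediate
9 | (2R,4aS,7R,8aS)-2,4a-dimethyl-7-(prop-1-en-2-yl)decahydronaphthalen-2-ol, axial OH | O[C@]1(C)CC[C@]2(C)CC[C@@H](C(C)=C)C[C@H]2C1 | intermediate
10 | 2,4-dibromo-1-fluorobenzene | Fc1ccc(Br)cc1Br | starting material
11 | potassium alkoxide of 9 | [K+].[O-][C@]1(C)CC[C@]2(C)CC[C@@H](C(C)=C)C[C@H]2C1 | intermediate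
12 | 2,4-dibromo-1-{[(2R,4aS,7R,8aS)-2,4a-dimethyl-7-(prop-1-en-2-yl)decahydronaphthalen-2-yl]oxy}benzene | Brc1cc(Br)ccc1O[C@]1(C)CC[C@]2(C)CC[C@@H](C(C)=C)C[C@H]2C1 | intermediate
13 | 2-[(2R,4aS,7R,8aS)-7-(2,4-dibromophenoxy)-4a,7-dimethyldecahydronaphthalen-2-yl]propan-2-ol | Brc1cc(Br)ccc1O[C@]1(C)CC[C@]2(C)CC[C@@H](C(C)(C)O)C[C@H]2C1 | intermediate
14 | 2-allylphenol | C=CCc1ccccc1O | starting material
15 | 2-allyl-1,4-benzoquinone | C=CCC1=CC(=O)C=CC1=O | intermediate
16 | dilithiated aryl ether (ortho C–Li, side-chain O–Li) | [Li]c1cc(Br)ccc1O[C@]1(C)CC[C@]2(C)CC[C@@H](C(C)(C)O[Li])C[C@H]2C1 | intermediate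
17 | p-quinol, 2-allyl-4-aryl-4-hydroxycyclohexa-2,5-dienone, both epimers at the carbinol carbon | C=CCC1=CC(O)(c2cc(Br)ccc2O[C@]2(C)CC[C@]3(C)CC[C@@H](C(C)(C)O)C[C@H]3C2)C=CC1=O | intermediate
18 | 3-allyl-5'-bromo-2'-{[(2R,4aS,7R,8aS)-7-(2-hydroxypropan-2-yl)-2,4a-dimethyldecahydronaphthalen-2-yl]oxy}biphenyl-4-ol | Brc1ccc(O[C@]2(C)CC[C@]3(C)CC[C@@H](C(C)(C)O)C[C@H]3C2)c(-c2ccc(O)c(CC=C)c2)c1 | intermediate
19 | allylboronic acid pinacol ester | C=CCB1OC(C)(C)C(C)(C)O1 | starting material
20 | CNP0342687.1 (3R,5S,7R,10S) | C=CCc1ccc(O[C@]2(C)CC[C@]3(C)CC[C@@H](C(C)(C)O)C[C@H]3C2)c(-c2ccc(O)c(CC=C)c2)c1 | target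

**Total step count:** 9. **Longest linear sequence:** 8 (steps 1–6, 8 and 9). Step 7 is a one-step side branch.

**Steps most likely to fail**

Step 8 is the riskiest. Electron transfer from the aryllithium to the quinone, attack at the carbonyl next to the allyl group, or dienone–phenol migration of the quinol could each erode the yield. The fallback gives up the polarity-reversed partner and builds the biaryl by conventional cross-coupling.
- It sets out from 13. The less hindered para bromide is coupled first with 19 (Pd(OAc)2, SPhos, K3PO4) to give the 4-allyl-2-bromophenyl ether F1.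
- Commercial 2-allyl-4-bromophenol is borylated (B2pin2, Pd(dppf)Cl2, KOAc) to 2-allyl-4-(pinacolboryl)phenol F2.
- A Suzuki–Miyaura coupling of the two comes back to the route at 20.

Step 5 is second. The hydrogen between the two bromines of 10 is fairly acidic, so aryne formation or halogen scrambling may outrun substitution by the hindered axial alkoxide. The fallback replaces addition–elimination by ligand coupling at iodine.
- It sets out from 9. Alkoxide 11 is treated in toluene at rt with (2,4-dibromophenyl)(2,4,6-trimethoxyphenyl)iodonium tosylate F3.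
- This salt is made in one pot from 2,4-dibromo-1-iodobenzene, mCPBA, TsOH and 1,3,5-trimethoxybenzene.
- It transfers its electron-poorer, ortho-substituted aryl group and comes back to the route at 12.

Step 4 is third. The facial selectivity of direct methyl addition may be only moderate. The fallback puts the C3 carbon in under thermodynamic control.
- It sets out from 8. Dimethylsulfoxonium methylide (Me3S(O)I, NaH, DMSO) adds reversibly, so the new C–C bond ends equatorial. This gives the spiro-epoxide with axial oxygen F4.
- LiEt3BH opens the epoxide at its CH2 terminus and comes back to the route at 9.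

**Further compounds**
F1 | step 8 | 2-[(2R,4aS,7R,8aS)-7-(4-allyl-2-bromophenoxy)-4a,7-dimethyldecahydronaphthalen-2-yl]propan-2-ol | C=CCc1ccc(O[C@]2(C)CC[C@]3(C)CC[C@@H](C(C)(C)O)C[C@H]3C2)c(Br)c1
F2 | step 8 | 2-allyl-4-(4,4,5,5-tetramethyl-1,3,2-dioxaborolan-2-yl)phenol | C=CCc1cc(B2OC(C)(C)C(C)(C)O2)ccc1O
F3 | step 5 | (2,4-dibromophenyl)(2,4,6-trimethoxyphenyl)iodonium 4-methylbenzenesulfonate | COc1cc(OC)c([I+]c2ccc(Br)cc2Br)c(OC)c1.Cc1ccc(S(=O)(=O)[O-])cc1
F4 | step 4 | C3 spiro-epoxide of 8 (axial alpha oxygen, equatorial beta CH2) | O1[C@]2(C1)CC[C@]3(C)CC[C@@H](C(C)=C)C[C@H]3C2
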